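(All constants stand for no real mixture; no experiment stands behind them.)

I began with the gas.

substrate 0.23 M; gas phase 46 mM (held); time 1.5 h

    dissolved gas ⇌ dormant form (K1 = 130, k1 = 1.1 × 10⁻⁴ /s)
    target ⇌ isomer of the product (K2 = 5.5, k2 = 3.2 × 10⁻⁴ /s)
    substrate + target → side product (k3 = 2.5 × 10⁻⁴ /M/s)
    gas phase ⇌ dissolved gas, rate k4*(csat - [dissolved gas]) (k4 = 6.8 × 10⁻⁴ /s, csat = 46 mM)
    substrate + dissolved gas → target (k5 = 0.0025 /M/s)

- percentages count the substrate that a species holds: one side product counts as two
- at the start none of the gas is dissolved
- run time (flask): 1.5 h

1. the target standing at 1.5 h, as a percentage of the substrate charged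
2. the change that raises the amount of target at 1.5 h, in percent of the substrate charged most ("none" if none brings more than 2 percentage points) (Monday's / Saturday's / none)
3. amount of target at 1.5 h, in percent of the substrate charged, after Monday's

The gas phase was held, so [dissolved gas] climbed from nothing until transfer in matched the losses to target and dormant form. Dormant form and isomer of the product began empty, and as a simplification of my own I left out their ways back. The climb took about 12.2 min, shorter than the run, so I used a level that stands: transfer coefficient times saturation, over the sum of the transfer coefficient and the two first-order losses, the one to target being pseudo-first-order in [substrate]. With substrate as charged this gave 22.9 mM. But that level eats substrate, so I went round again with the mid-run [substrate], 0.194 M, and got 24.5 mM, the standing gas level.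

Target drained mostly to isomer: the half-life of target by that step alone, forward rate only, was 0.60 h, shorter than its 3.3 h towards side product with substrate as charged. Feed against drain, started after the climb, gave me 11.5%.

The same round for Monday's, at 0.159 M, gave 52.7 mM and 20.4%. For Saturday's, at 0.183 M, it gave 32.5 mM and 14.7%, less than Monday's.

The forecast said 12%, Monday's and 20.5%, holding that “doubling the transfer coefficient raises the gas level by only about a third”; my first figure lay lower than its 12%.

The flask gave 11.9%, and Monday's won with 9.2 percentage points against 3.4 points, reaching 21.1%.

The flask had not come to rest at 1.5 h, where [dissolved gas] read 0.0252 M against my 24.5 mM. At 15.0 h target stood at 12.8%, but substrate had fallen from 74.1% to 0.691% and isomer had grown from 10.5% to 69.1%. Isomer over target then read 5.40, close to 5.5, while dormant form over dissolved gas read 4.98, far below 130. The standing level at that substrate came to 39.4 mM; the reading was 0.0396 M.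

For the neighbour flask read at 40 min, the same round put the mid-run [substrate] at 0.214 M, the standing level at 23.6 mM and target at 6.75%. That flask gave 0.0226 M and 6.71%.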